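**Retrosynthetic overview**

1. Target ⇐ anisoylation, hydroxyl-directed epoxidation and 1,3-anti reduction of a trans-fused dauc-8-en-6-one ⇐ ring-closing metathesis (C8=C9, seven-membered ring) of a cyclopentyl methallyl ketone that carries methyl and allyl on C1.
2. That ketone ⇐ strain-release C–C cleavage of a bicyclo[3.2.0]heptan-6-one; the four-membered ring C5–C6–CH2–C1 is a temporary ring whose CH2 is the latent C1 methyl.
3. Key disconnection C1–C5: intramolecular ketene–olefin [2+2] cycloaddition of C5=C6=O with a C1=CH2 olefin of an acyclic acid; it closes the cyclopentane and sets the quaternary C1 and C5.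
4. Enabling feature: C5 is the only α-carbon of the oxygen-bearing C6 (so C6 can be raised to a ketene), C1 lies three atoms away through C4–C3–C2 (the cyclopentane), and the C1 methyl carbon is 1,3 to C6, so it can be the fourth atom of a cyclobutanone.
5. The acid ⇐ (S)-terpinen-4-ol (supplies C1–C6, both alkyl branches and the C4 carbinol centre) by ozonolysis and enol triflate/allyl coupling. Ring order: cyclopentane (with temporary cyclobutane) → cycloheptene → oxirane.

Key step: step 6

Remark: atoms are numbered as in daucane (C1 = ring-fusion carbon with CH3, C4 = carbinol carbon with isopropyl, C5 = ring-fusion CH, C6 = ester-bearing carbon, C8/C9 = oxirane carbons); (S)-terpinen-4-ol is assumed to be purchasable in enantiomerically enriched form.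

**Route**

Step 1
Reactants: 1 (S)-terpinen-4-ol
Product: 2 (S)-terpinen-4-ol triethylsilyl ether
Conditions: TESOTf, 2,6-lutidine, CH2Cl2, 0 °C to rt
Reagents that add atoms: triethylsilyl trifluoromethanesulfonate, CC[Si](CC)(CC)OS(=O)(=O)C(F)(F)F
Why: Silyl ether protection of the hindered tertiary alcohol with the silyl triflate/lutidine pair masks the hydroxyl that would otherwise form a lactol with the later C1 ketone and a β-lactone with the later ketene; no stereocentre is touched.

Step 2
Reactants: 2 (S)-terpinen-4-ol triethylsilyl ether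
Product: 4 methyl (3S)-6-oxo-3-(propan-2-yl)-3-[(triethylsilyl)oxy]heptanoate, via methoxy hydroperoxide 3 (not isolated)
Conditions: O3, CH2Cl2/MeOH, NaHCO3, −78 °C; then Ac2O, Et3N, 0 °C to rt
Reagents that add atoms: ozone, [O-][O+]=O; methanol, CO
Why: Criegee ozonolysis in methanol traps the less substituted carbonyl oxide as the α-methoxy hydroperoxide while C1 emerges as the methyl ketone, and acetylation with base-induced elimination then gives the methyl ester, so the two termini are differentiated in one flask without touching C4.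

Step 3
Reactants: 4 methyl (3S)-6-oxo-3-(propan-2-yl)-3-[(triethylsilyl)oxy]heptanoate
Product: 5 methyl (3S)-3-(propan-2-yl)-3-[(triethylsilyl)oxy]-6-{[(trifluoromethyl)sulfonyl]oxy}hept-6-enoate
Conditions: KHMDS, THF, −78 °C; then PhNTf2, −78 to 0 °C
Reagents that add atoms: N-phenylbis(trifluoromethanesulfonimide), O=S(=O)(N(c1ccccc1)S(=O)(=O)C(F)(F)F)C(F)(F)F
Why: Kinetic enolisation of the methyl ketone on its methyl side (the hindered, less acidic ester α-CH2 is not deprotonated at −78 °C) followed by O-triflation is a standard enol triflate formation.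

Step 4
Reactants: 5 methyl (3S)-3-(propan-2-yl)-3-[(triethylsilyl)oxy]-6-{[(trifluoromethyl)sulfonyl]oxy}hept-6-enoate
Product: 6 methyl (3S)-6-methylidene-3-(propan-2-yl)-3-[(triethylsilyl)oxy]non-8-enoate
Conditions: allylSnBu3, Pd(PPh3)4 (cat.), LiCl, THF, 65 °C
Reagents that add atoms: allyltributylstannane, C=CC[Sn](CCCC)(CCCC)CCCC
Why: Stille coupling of a vinyl triflate with an allylstannane forms the sp2–sp3 bond under neutral conditions and gives the 1,1-disubstituted olefin whose CH2 is the latent C1 methyl and whose allyl arm is C10–C9.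

Step 5
Reactants: 6 methyl (3S)-6-methylidene-3-(propan-2-yl)-3-[(triethylsilyl)oxy]non-8-enoate
Product: 7 (3S)-6-methylidene-3-(propan-2-yl)-3-[(triethylsilyl)oxy]non-8-enoic acid
Conditions: LiOH·H2O, THF/MeOH/H2O, 45 °C; then AcOH to pH 5
Reagents that add atoms: lithium hydroxide, [Li+].[OH-]
Why: Ester hydrolysis (saponification) under mild base leaves the tertiary silyl ether and the skipped diene untouched.

Step 6
Reactants: 7 (3S)-6-methylidene-3-(propan-2-yl)-3-[(triethylsilyl)oxy]non-8-enoic acid
Product: 10 (1R,4R,5R)-1-(prop-2-en-1-yl)-4-(propan-2-yl)-4-[(triethylsilyl)oxy]bicyclo[3.2.0]heptan-6-one, via acid chloride 8 (not isolated), via ketene 9 (not isolated)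
Conditions: 1-chloro-N,N,2-trimethylprop-1-en-1-amine, CH2Cl2, 0 °C to rt; then slow addition to Et3N, toluene, 110 °C, high dilution
Reagents that add atoms: none
Why: The chloroenamine converts the acid into the acid chloride under neutral conditions and triethylamine dehydrochlorinates it to the aldoketene C5=C6=O, which adds across the 1,1-disubstituted olefin in a thermal ketene–alkene [2+2] cycloaddition; the closest known reaction type is the intramolecular cycloaddition of ketenes tethered by three atoms to 2-substituted 1-alkenes, which gives bicyclo[3.2.0]heptan-6-ones. The cyclopentane closes by the C5–C1 bond over the C4–C3–C2 tether with the second olefin carbon outside the ring (exo mode), and the temporary cyclobutanone is completed by the C6–CH2 bond. No regiocontrol is needed at C5, because the ketene can only form on the single α-carbon of the acid; the electrophilic C6 bonds to the terminal CH2 so that positive charge develops on the disubstituted C1, which bonds to C5, and the remote monosubstituted vinyl group cannot reach the ketene through a small ring. Addition is suprafacial on the olefin, so the four-membered ring is cis-fused and C6 and the methylene that becomes the C1 methyl lie on the same face of the cyclopentane, which fixes the C1/C5 relationship of the trans-hydroazulene. The ketene face is chosen by C4: the larger isopropyl group should take the convex side of the forming bicycle, placing C6 cis to the silyloxy group as in the target. The step needs cycloaddition to outrun ketene dimerisation, which slow addition at high dilution and the proximity of the nucleophilic olefin should secure.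

Step 7
Reactants: 10 (1R,4R,5R)-1-(prop-2-en-1-yl)-4-(propan-2-yl)-4-[(triethylsilyl)oxy]bicyclo[3.2.0]heptan-6-one
Product: 11 6-(2-methylprop-2-en-1-yl)-1-(prop-2-en-1-yl)-4-(propan-2-yl)-4-[(triethylsilyl)oxy]bicyclo[3.2.0]heptan-6-ol (methallyl on the convex face; ring centres as in 10)
Conditions: 2-methylallylmagnesium chloride, THF, −78 °C; then aq. NH4Cl
Reagents that add atoms: 2-methylallylmagnesium chloride, CC(=C)C[Mg]Cl
Why: Grignard 1,2-addition to the strained, electrophilic cyclobutanone should occur from the convex face; the configuration of the new carbinol centre is irrelevant because it returns to a ketone in the next step.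

Step 8
Reactants: 11 the methallyl cyclobutanol
Product: 12 1-[(1R,2R,5R)-2-methyl-2-(prop-2-en-1-yl)-5-(propan-2-yl)-5-[(triethylsilyl)oxy]cyclopentyl]-3-methylbut-3-en-1-one
Conditions: [Rh(OH)(cod)]2 (cat.), rac-BINAP, toluene, 40–60 °C
Reagents that add atoms: none
Why: Rhodium-catalysed ring opening of a tert-cyclobutanol: the rhodium alkoxide undergoes strain-releasing β-carbon elimination of the less substituted C6–CH2 bond to a primary alkylrhodium without β-hydrogen, which is protonated by further alcohol, unmasking the C6 ketone and the C1 methyl without touching C1 or C5.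

Step 9
Reactants: 12 the cyclopentyl methallyl ketone
Product: 13 (1R,4R,5R)-4-[(triethylsilyl)oxy]dauc-8-en-6-one
Conditions: Grubbs II catalyst (cat.), CH2Cl2, 40 °C, high dilution
Reagents that add atoms: none
Why: Ring-closing olefin metathesis between the allyl and methallyl olefins, held trans on the cyclopentane, closes the seven-membered ring with a necessarily cis trisubstituted C8=C9 bond and expels ethylene.

Step 10
Reactants: 13 (1R,4R,5R)-4-[(triethylsilyl)oxy]dauc-8-en-6-one
Product: 14 (1R,4R,5R)-4-hydroxydauc-8-en-6-one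
Conditions: HF·pyridine, pyridine, THF, 0 °C to rt
Reagents that add atoms: none
Why: Fluoride-mediated desilylation under buffered, weakly acidic conditions avoids base-induced conjugation of the β,γ-unsaturated ketone and retro-aldol of the freed β-hydroxy ketone.

Step 11
Reactants: 14 (1R,4R,5R)-4-hydroxydauc-8-en-6-one
Product: 15 (1R,4R,5S,6S)-dauc-8-ene-4,6-diol
Conditions: Me4NBH(OAc)3, MeCN/AcOH, −30 to −20 °C
Reagents that add atoms: none
Why: Hydroxyl-directed 1,3-anti reduction (Evans–Saksena type): the C4 hydroxyl binds boron and delivers hydride to the face of C6 on which it sits, which should place the new C6 hydroxyl anti to the C4 hydroxyl, while the olefin is inert.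

Step 12
Reactants: 15 (1R,4R,5S,6S)-dauc-8-ene-4,6-diol
Product: 16 (1R,4R,5S,6S,8R,9S)-8,9-epoxydaucane-4,6-diol
Conditions: VO(acac)2 (cat.), t-BuOOH, CH2Cl2, 0 °C to rt
Reagents that add atoms: tert-butyl hydroperoxide, CC(C)(C)OO
Why: Vanadium-catalysed hydroxyl-directed epoxidation of a homoallylic alcohol: coordination of the C6 hydroxyl should deliver oxygen to the face of C8=C9 syn to that hydroxyl, as in the target oxirane.

Step 13
Reactants: 16 (1R,4R,5S,6S,8R,9S)-8,9-epoxydaucane-4,6-diol
Product: 17 (1R,4R,5S,6S,8R,9S)-8,9-epoxy-4-hydroxydaucan-6-yl 4-methoxybenzoate (CNP0235939.1)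
Conditions: 4-methoxybenzoyl chloride, Et3N, DMAP (cat.), CH2Cl2, 0 °C to rt
Reagents that add atoms: 4-methoxybenzoyl chloride, COc1ccc(cc1)C(Cl)=O
Why: DMAP-catalysed esterification acylates the secondary C6 alcohol only, since the tertiary C4 alcohol is too hindered and the epoxide tolerates the mild base.

**Compound list**

1 | (S)-terpinen-4-ol [(1S)-4-methyl-1-(propan-2-yl)cyclohex-3-en-1-ol] | CC1=CC[C@](O)(C(C)C)CC1 | starting material
2 | (S)-terpinen-4-ol triethylsilyl ether | CC1=CC[C@](O[Si](CC)(CC)CC)(C(C)C)CC1 | intermediate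
3 | (5S)-7-hydroperoxy-7-methoxy-5-(propan-2-yl)-5-[(triethylsilyl)oxy]heptan-2-one (both C7 epimers) | COC(OO)C[C@](O[Si](CC)(CC)CC)(C(C)C)CCC(C)=O | intermediate
4 | methyl (3S)-6-oxo-3-(propan-2-yl)-3-[(triethylsilyl)oxy]heptanoate | COC(=O)C[C@](O[Si](CC)(CC)CC)(C(C)C)CCC(C)=O | intermediate
5 | methyl (3S)-3-(propan-2-yl)-3-[(triethylsilyl)oxy]-6-{[(trifluoromethyl)sulfonyl]oxy}hept-6-enoate | COC(=O)C[C@](O[Si](CC)(CC)CC)(C(C)C)CCC(=C)OS(=O)(=O)C(F)(F)F | intermediate
6 | methyl (3S)-6-methylidene-3-(propan-2-yl)-3-[(triethylsilyl)oxy]non-8-enoate | COC(=O)C[C@](O[Si](CC)(CC)CC)(C(C)C)CCC(=C)CC=C | intermediate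
7 | (3S)-6-methylidene-3-(propan-2-yl)-3-[(triethylsilyl)oxy]non-8-enoic acid | OC(=O)C[C@](O[Si](CC)(CC)CC)(C(C)C)CCC(=C)CC=C | intermediate
8 | (3S)-6-methylidene-3-(propan-2-yl)-3-[(triethylsilyl)oxy]non-8-enoyl chloride | ClC(=O)C[C@](O[Si](CC)(CC)CC)(C(C)C)CCC(=C)CC=C | intermediate
9 | (3R)-6-methylidene-3-(propan-2-yl)-3-[(triethylsilyl)oxy]nona-1,8-dien-1-one (ketene) | O=C=C[C@](O[Si](CC)(CC)CC)(C(C)C)CCC(=C)CC=C | intermediate
10 | (1R,4R,5R)-1-(prop-2-en-1-yl)-4-(propan-2-yl)-4-[(triethylsilyl)oxy]bicyclo[3.2.0]heptan-6-one (cis-fused; silyloxy on the cyclobutanone face, isopropyl on the convex face) | O=C1C[C@]2(CC=C)CC[C@@](O[Si](CC)(CC)CC)(C(C)C)[C@H]12 | intermediate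
11 | 6-(2-methylprop-2-en-1-yl)-1-(prop-2-en-1-yl)-4-(propan-2-yl)-4-[(triethylsilyl)oxy]bicyclo[3.2.0]heptan-6-ol (methallyl on the convex face) | C=C(C)C[C@@]1(O)C[C@]2(CC=C)CC[C@@](O[Si](CC)(CC)CC)(C(C)C)[C@H]12 | intermediate
12 | 1-[(1R,2R,5R)-2-methyl-2-(prop-2-en-1-yl)-5-(propan-2-yl)-5-[(triethylsilyl)oxy]cyclopentyl]-3-methylbut-3-en-1-one (acyl cis to 2-methyl and to silyloxy) | C=C(C)CC(=O)[C@H]1[C@](O[Si](CC)(CC)CC)(C(C)C)CC[C@]1(C)CC=C | intermediate
13 | (1R,4R,5R)-4-[(triethylsilyl)oxy]dauc-8-en-6-one (trans-fused) | O=C1CC(C)=CC[C@@]2(C)CC[C@@](O[Si](CC)(CC)CC)(C(C)C)[C@H]12 | intermediate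
14 | (1R,4R,5R)-4-hydroxydauc-8-en-6-one | O=C1CC(C)=CC[C@@]2(C)CC[C@@](O)(C(C)C)[C@H]12 | intermediate
15 | (1R,4R,5S,6S)-dauc-8-ene-4,6-diol | O[C@H]1CC(C)=CC[C@@]2(C)CC[C@@](O)(C(C)C)[C@H]12 | intermediate
16 | (1R,4R,5S,6S,8R,9S)-8,9-epoxydaucane-4,6-diol | O[C@H]2C[C@@]3(C)O[C@H]3C[C@@]3(C)CC[C@@](O)(C(C)C)[C@H]23 | intermediate
17 | (1R,4R,5S,6S,8R,9S)-8,9-epoxy-4-hydroxydaucan-6-yl 4-methoxybenzoate | COc1ccc(C(=O)O[C@H]2C[C@@]3(C)O[C@H]3C[C@@]3(C)CC[C@@](O)(C(C)C)[C@H]23)cc1 | target

**Step count and risks**

Total step count: 13. Longest linear sequence: 13 steps (1 to 17; the route is fully linear).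

Steps most likely to fail:

Step 8. The rhodium alkoxide of 11 is also a homoallylic alkoxide, so retro-allylation (β-carbon elimination of the methallyl group through a six-membered transition state) may compete with the strain-releasing ring opening, and cleavage of the ring-fusion bond instead of the C6–CH2 bond is also possible. The fallback sets out from cyclobutanone 10 and introduces the allylic unit only after the ring has been opened. Addition of methyllithium (CeCl3, THF, −78 °C) should give the tertiary 6-methylcyclobutanol F1. The same rhodium-catalysed ring opening, now with no allylic group on the carbinol carbon, should give the cyclopentyl methyl ketone F2. Palladium-catalysed α-alkenylation of its methyl-side enolate with 2-bromopropene (LiHMDS, Pd2(dba)3, P(t-Bu)3, toluene) then comes back to the route at 12.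

Step 6. Dimerisation of the aldoketene and ene-type side reactions may outrun the intramolecular cycloaddition at the temperature it requires. The fallback sets out from acid 7 and uses a keteniminium ion, which is more electrophilic and does not dimerise. Amide coupling with pyrrolidine (EDC, HOBt, CH2Cl2) gives the pyrrolidine amide F3. Triflic anhydride and 2,4,6-collidine in 1,2-dichloroethane at reflux generate the keteniminium ion, whose intramolecular [2+2] cycloaddition with the same olefin should give the cyclobutaniminium triflate F4. Hydrolysis with aqueous NaHCO3 comes back to the route at 10.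

Step 12. Facial selectivity of the epoxidation may be poor if delivery from the C6 hydroxyl competes with steric approach to the other face or with coordination to the C4 hydroxyl. The fallback sets out from diol 15 and replaces substrate direction by reagent control. Acylation with 4-methoxybenzoyl chloride (Et3N, DMAP) gives the ester 4-hydroxydauc-8-en-6-yl 4-methoxybenzoate F5. A catalyst-controlled dioxirane epoxidation of the trisubstituted olefin (fructose-derived chiral ketone, Oxone, buffered MeCN/dimethoxymethane/H2O, 0 °C; both ketone enantiomers are available, so the face is set by the reagent) comes back to the route at 17.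

Further compounds
F1 | step 8 | 6-methyl-1-(prop-2-en-1-yl)-4-(propan-2-yl)-4-[(triethylsilyl)oxy]bicyclo[3.2.0]heptan-6-ol (methyl on the convex face) | C[C@@]1(O)C[C@]2(CC=C)CC[C@@](O[Si](CC)(CC)CC)(C(C)C)[C@H]12
F2 | step 8 | 1-[(1R,2R,5R)-2-methyl-2-(prop-2-en-1-yl)-5-(propan-2-yl)-5-[(triethylsilyl)oxy]cyclopentyl]ethan-1-one | CC(=O)[C@H]1[C@](O[Si](CC)(CC)CC)(C(C)C)CC[C@]1(C)CC=C
F3 | step 6 | (3S)-6-methylidene-3-(propan-2-yl)-1-(pyrrolidin-1-yl)-3-[(triethylsilyl)oxy]non-8-en-1-one | O=C(C[C@](O[Si](CC)(CC)CC)(C(C)C)CCC(=C)CC=C)N1CCCC1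
F4 | step 6 | 1-{1-(prop-2-en-1-yl)-4-(propan-2-yl)-4-[(triethylsilyl)oxy]bicyclo[3.2.0]heptan-6-ylidene}pyrrolidin-1-ium triflate (ring centres as in 10) | C1CC[N+](C1)=C1C[C@]2(CC=C)CC[C@@](O[Si](CC)(CC)CC)(C(C)C)[C@H]12.[O-]S(=O)(=O)C(F)(F)F
F5 | step 12 | (1R,4R,5S,6S)-4-hydroxydauc-8-en-6-yl 4-methoxybenzoate | COc1ccc(C(=O)O[C@H]2CC(C)=CC[C@@]3(C)CC[C@@](O)(C(C)C)[C@H]23)cc1
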